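Ring A (the tetrahydropyran) is disconnected at the O1–C6 bond. The feature used is its ether oxygen O1: one neighbour is C2, which carries the pyridone, and the other is the CH2 group C6, which is attached to the sp2 ring carbon C5. A free C2 hydroxyl can therefore be joined to a rhodium carbenoid generated at C6 beside a C5 ketone. In one operation the key step forms O1–C6, closes ring A and leaves the C5 carbonyl for the Z-selective olefination. Its precursor is an acyclic anti (1R,2R) hydroxy diazoketone bearing the O,O'-dibenzylated N-hydroxypyridone at C2 and the methyl group at C3; one asymmetric crotylboration sets both stereocentres.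

Key step: step 12

Remark: ring A is numbered O1, C2 (pyridone-bearing), C3 (methyl), C4, C5 (alkylidene), C6 throughout, also for the open-chain precursors; the target has (2R,3R) trans ring centres, a (5Z) exocyclic alkene with the chain cis to C6, and a (6R) side-chain centre; (+)-Ipc2BOMe means the borinate made from (−)-α-pinene.

Step 1
Reactants: 1 ethyl 3-oxo-4-phenylbutanoate
Product: 3 4-hydroxy-5-phenyl-2H-pyran-2-one, via formyl keto ester 2 (not isolated)
Conditions: LDA (3.2 equiv), THF, 0 °C; HCO2Et, −78 to 0 °C; aq. HCl; then DBU, PhMe, 80 °C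
Reagents that add atoms: ethyl formate, CCOC=O
Why: Claisen-type C-formylation at the benzylic γ-carbon of the doubly deprotonated β-keto ester gives 2, whose enol oxygen lactonises onto the ester under DBU (the acylation–cyclisation route to 4-hydroxy-2-pyranones); no stereocentre is formed.

Step 2
Reactants: 3 4-hydroxy-5-phenyl-2H-pyran-2-one; 4 O-benzylhydroxylamine
Product: 5 1-(benzyloxy)-4-hydroxy-5-phenylpyridin-2(1H)-one
Conditions: EtOH/H2O (1:1), 90 °C
Reagents that add atoms: none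
Why: Pyranone-to-pyridone exchange, in which the alkoxyamine opens the enol lactone by N-acylation and the amide nitrogen then condenses with the unmasked formyl carbon with loss of water; no stereocentre is formed.

Step 3
Reactants: 5 1-(benzyloxy)-4-hydroxy-5-phenylpyridin-2(1H)-one
Product: 6 1,4-bis(benzyloxy)-5-phenylpyridin-2(1H)-one
Conditions: BnBr, K2CO3, DMF, rt to 50 °C
Reagents that add atoms: benzyl bromide, BrCc1ccccc1
Why: Williamson O-alkylation of the acidic vinylogous acid oxygen (4-OH), the usual outcome for N-substituted 4-hydroxy-2-pyridones with benzylic halides and carbonate base.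

Step 4
Reactants: 6 1,4-bis(benzyloxy)-5-phenylpyridin-2(1H)-one
Product: 7 1,4-bis(benzyloxy)-3-iodo-5-phenylpyridin-2(1H)-one
Conditions: N-iodosuccinimide, MeCN, cat. TFA, rt
Reagents that add atoms: N-iodosuccinimide, O=C1CCC(=O)N1I
Why: Electrophilic iodination at C3 of the pyridone, the only enol-ether/enamide-type nucleophilic CH because C5 is blocked by phenyl.

Step 5
Reactants: 7 1,4-bis(benzyloxy)-3-iodo-5-phenylpyridin-2(1H)-one
Product: 9 1,4-bis(benzyloxy)-2-oxo-5-phenyl-1,2-dihydropyridine-3-carbaldehyde, via pyridonyl Grignard 8 (not isolated)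
Conditions: iPrMgCl·LiCl, THF, −40 °C; DMF, −40 to 0 °C; aq. NH4Cl
Reagents that add atoms: N,N-dimethylformamide, CN(C)C=O
Why: Iodine–magnesium exchange gives the chelate-stabilised Grignard 8 at low temperature and DMF formylates it (Bouveault-type formylation), which avoids exposing the N–OBn group to a strong amide or alkyllithium base.

Step 6
Reactants: 9 1,4-bis(benzyloxy)-2-oxo-5-phenyl-1,2-dihydropyridine-3-carbaldehyde; 10 trans-but-2-ene
Product: 14 1,4-bis(benzyloxy)-3-[(1R,2R)-1-hydroxy-2-methylbut-3-en-1-yl]-5-phenylpyridin-2(1H)-one, via crotylpotassium 11 (not isolated), via crotylborane 12 (not isolated), via borinate 13 (not isolated)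
Conditions: KOtBu, n-BuLi, THF, −78 to −45 °C; (+)-Ipc2BOMe, −78 °C; BF3·OEt2; then 9, −78 °C; 3 M NaOH, 30% H2O2, 0 °C to rt
Reagents that add atoms: none
Why: Brown asymmetric crotylboration through a closed chair transition state, in which the E geometry of 12 fixes the anti C2/C3 relationship and the isopinocampheyl groups from (−)-α-pinene direct the crotyl unit to the Re face of the aldehyde, so that the (1R,2R) alcohol should result after oxidative cleavage of 13.

Step 7
Reactants: 14 1,4-bis(benzyloxy)-3-[(1R,2R)-1-hydroxy-2-methylbut-3-en-1-yl]-5-phenylpyridin-2(1H)-one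
Product: 15 1,4-bis(benzyloxy)-3-[(1R,2R)-2-methyl-1-(triethylsilyloxy)but-3-en-1-yl]-5-phenylpyridin-2(1H)-one
Conditions: TESOTf, 2,6-lutidine, CH2Cl2, −78 to 0 °C
Reagents that add atoms: triethylsilyl trifluoromethanesulfonate, CC[Si](CC)(CC)OS(=O)(=O)C(F)(F)F
Why: Silyl ether formation with the reactive triflate on the hindered carbinol, needed because a free C2 hydroxyl would lactonise once C5 reaches the acid level; the stereocentres are not touched.

Step 8
Reactants: 15 1,4-bis(benzyloxy)-3-[(1R,2R)-2-methyl-1-(triethylsilyloxy)but-3-en-1-yl]-5-phenylpyridin-2(1H)-one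
Product: 17 1,4-bis(benzyloxy)-3-[(1R,2R)-4-hydroxy-2-methyl-1-(triethylsilyloxy)butyl]-5-phenylpyridin-2(1H)-one, via alkylborane 16 (not isolated)
Conditions: 9-BBN, THF, 0 °C to rt; then 3 M NaOH, 30% H2O2, 0 °C
Reagents that add atoms: hydrogen peroxide, OO
Why: Anti-Markovnikov hydroboration–oxidation with a bulky dialkylborane places oxygen only on the terminal carbon (C5) and creates no stereocentre.

Step 9
Reactants: 17 1,4-bis(benzyloxy)-3-[(1R,2R)-4-hydroxy-2-methyl-1-(triethylsilyloxy)butyl]-5-phenylpyridin-2(1H)-one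
Product: 18 (3R,4R)-4-[1,4-bis(benzyloxy)-2-oxo-5-phenyl-1,2-dihydropyridin-3-yl]-3-methyl-4-(triethylsilyloxy)butanoic acid
Conditions: TEMPO (cat.), PhI(OAc)2, MeCN/pH 7 phosphate buffer, rt
Reagents that add atoms: water, O
Why: Nitroxyl-catalysed oxidation of the primary alcohol through the aldehyde hydrate to the carboxylic acid; the α-carbon (C4) is a CH2 group, so no centre can epimerise.

Step 10
Reactants: 18 (3R,4R)-4-[1,4-bis(benzyloxy)-2-oxo-5-phenyl-1,2-dihydropyridin-3-yl]-3-methyl-4-(triethylsilyloxy)butanoic acid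
Product: 20 1,4-bis(benzyloxy)-3-[(1R,2R)-5-diazo-2-methyl-4-oxo-1-(triethylsilyloxy)pentyl]-5-phenylpyridin-2(1H)-one, via mixed anhydride 19 (not isolated)
Conditions: iBuOCOCl, Et3N, THF, −15 °C; then CH2N2 (Et2O solution), −15 to 0 °C
Reagents that add atoms: diazomethane, C=[N+]=[N-]
Why: C-acylation of diazomethane by the mixed carbonic anhydride 19 (the first stage of an Arndt–Eistert sequence) should give the terminal diazoketone and supplies C6.

Step 11
Reactants: 20 1,4-bis(benzyloxy)-3-[(1R,2R)-5-diazo-2-methyl-4-oxo-1-(triethylsilyloxy)pentyl]-5-phenylpyridin-2(1H)-one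
Product: 21 1,4-bis(benzyloxy)-3-[(1R,2R)-5-diazo-1-hydroxy-2-methyl-4-oxopentyl]-5-phenylpyridin-2(1H)-one
Conditions: Bu4NF, AcOH, THF, 0 °C
Reagents that add atoms: none
Why: Fluoride-mediated desilylation under acetic acid buffering, conditions that diazoketones and benzyl ethers tolerate.

Step 12
Reactants: 21 1,4-bis(benzyloxy)-3-[(1R,2R)-5-diazo-1-hydroxy-2-methyl-4-oxopentyl]-5-phenylpyridin-2(1H)-one
Product: 22 1,4-bis(benzyloxy)-3-[(2R,3R)-3-methyl-5-oxotetrahydro-2H-pyran-2-yl]-5-phenylpyridin-2(1H)-one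
Conditions: Rh2(OAc)4 (2 mol %), CH2Cl2, rt, slow addition of 21 (about 0.005 M final)
Reagents that add atoms: none
Why: Rh2(OAc)4, a dimeric carboxylate of divalent rhodium, expels N2 from 21 to give an electrophilic carbenoid at C6; the C2 hydroxyl adds to it to form an oxonium ylide, and proton transfer with release of the catalyst completes the O1–C6 bond. The closest known reaction type is the intramolecular O–H insertion of rhodium carbenoids derived from hydroxy diazoketones, which delivers 3-oxo cyclic ethers. Ring A closes in a six-membered mode in which the oxygen attacks the metal-bound carbon while the Rh=C bond stays outside the forming ring. No stereocentre is created, and C2 and C3 take no part in bond making, so the anti relationship from step 6 becomes the trans-2,3 arrangement of the ring. The step needs chemoselectivity for O–H insertion over C–H insertion (notably at C2–H), over ylide formation at the benzyl ether or pyridone oxygens and over addition to the arenes; the free hydroxyl is the most nucleophilic site and the only heteroatom that reaches C6 through a six-membered transition state. Slow addition at high dilution should suppress intermolecular insertion and carbene dimerisation.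

Step 13
Reactants: 22 1,4-bis(benzyloxy)-3-[(2R,3R)-3-methyl-5-oxotetrahydro-2H-pyran-2-yl]-5-phenylpyridin-2(1H)-one
Product: 24 1,4-bis(benzyloxy)-3-[(2R,3R,5Z)-3-methyl-5-(2-oxoethylidene)tetrahydro-2H-pyran-2-yl]-5-phenylpyridin-2(1H)-one, via dioxolane acetal 23 (not isolated)
Conditions: (1,3-dioxolan-2-ylmethyl)triphenylphosphonium bromide, KOtBu, THF, 0 °C; then 22, −78 °C to rt; then 1 M aq. oxalic acid, THF, 0 °C
Reagents that add atoms: (1,3-dioxolan-2-ylmethyl)triphenylphosphonium bromide, [Br-].C(C1OCCO1)[P+](c1ccccc1)(c1ccccc1)c1ccccc1; water, O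
Why: Wittig olefination of an α-alkoxy ketone with a non-conjugated ylide, a pairing known to place the new alkene substituent cis to the CH2O arm (here C6), so the (5Z) geometry is set in this step, and the allylic acetal 23 is then hydrolysed under acid too mild to isomerise the trisubstituted alkene.

Step 14
Reactants: 24 1,4-bis(benzyloxy)-3-[(2R,3R,5Z)-3-methyl-5-(2-oxoethylidene)tetrahydro-2H-pyran-2-yl]-5-phenylpyridin-2(1H)-one
Product: 25 1,4-bis(benzyloxy)-3-[(2R,3R,5Z)-5-[(2E)-3-iodoprop-2-en-1-ylidene]-3-methyltetrahydro-2H-pyran-2-yl]-5-phenylpyridin-2(1H)-one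
Conditions: CrCl2, CHI3, THF/1,4-dioxane, 0 °C to rt, dark
Reagents that add atoms: iodoform, IC(I)I
Why: Takai iodo-olefination, in which the geminal dichromium reagent adds to the aldehyde and eliminates to the (E)-alkenyl iodide, while the existing Z alkene takes no part.

Step 15
Reactants: 26 (R)-2-methylbutanoic acid
Product: 27 (R)-N-methoxy-N,2-dimethylbutanamide
Conditions: MeNH(OMe)·HCl, EDC·HCl, N-methylmorpholine, CH2Cl2, 0 °C to rt
Reagents that add atoms: N,O-dimethylhydroxylamine hydrochloride, CNOC.Cl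
Why: Carbodiimide amide coupling to the Weinreb amide under a weak amine base that should not epimerise the α-stereocentre.

Step 16
Reactants: 27 (R)-N-methoxy-N,2-dimethylbutanamide
Product: 29 2-[(1E,3R)-3-methylpent-1-en-1-yl]-4,4,5,5-tetramethyl-1,3,2-dioxaborolane, via aldehyde 28 (not isolated)
Conditions: iBu2AlH, Et2O, −78 °C; aq. potassium sodium tartrate; dried solution added to CrCl2, LiI, Cl2CHBpin, THF, rt
Reagents that add atoms: 2-(dichloromethyl)-4,4,5,5-tetramethyl-1,3,2-dioxaborolane, ClC(Cl)B1OC(C)(C)C(C)(C)O1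
Why: Hydride reduction of the Weinreb amide stops at the chelated hemiaminal and releases the volatile aldehyde 28 on work-up, and the Takai–Utimoto boryl-olefination then gives the (E)-alkenylboronate without base, so the α-stereocentre should be preserved.

Step 17
Reactants: 25 1,4-bis(benzyloxy)-3-[(2R,3R,5Z)-5-[(2E)-3-iodoprop-2-en-1-ylidene]-3-methyltetrahydro-2H-pyran-2-yl]-5-phenylpyridin-2(1H)-one; 29 2-[(1E,3R)-3-methylpent-1-en-1-yl]-4,4,5,5-tetramethyl-1,3,2-dioxaborolane
Product: 30 1,4-bis(benzyloxy)-3-[(2R,3R,5Z)-3-methyl-5-[(2E,4E,6R)-6-methylocta-2,4-dien-1-ylidene]tetrahydro-2H-pyran-2-yl]-5-phenylpyridin-2(1H)-one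
Conditions: Pd(PPh3)4 (5 mol %), aq. K3PO4, THF, rt, dark
Reagents that add atoms: none
Why: Suzuki–Miyaura coupling of an alkenyl iodide with an alkenylboronate at zerovalent palladium proceeds with retention of both alkene geometries under mild aqueous base.

Step 18
Reactants: 30 1,4-bis(benzyloxy)-3-[(2R,3R,5Z)-3-methyl-5-[(2E,4E,6R)-6-methylocta-2,4-dien-1-ylidene]tetrahydro-2H-pyran-2-yl]-5-phenylpyridin-2(1H)-one
Product: 31 1,4-dihydroxy-3-[(2R,3R,5Z)-3-methyl-5-[(2E,4E,6R)-6-methylocta-2,4-dien-1-ylidene]tetrahydro-2H-pyran-2-yl]-5-phenylpyridin-2(1H)-one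
Conditions: BCl3, pentamethylbenzene, CH2Cl2, −78 °C; MeOH quench at −78 °C
Reagents that add atoms: none
Why: Lewis-acid debenzylation with a non-basic cation scavenger, in which both benzyl groups sit on acidic, ester-like oxygens and should cleave at low temperature without reduction of the N–O bond, while pentamethylbenzene keeps the benzyl cations away from the triene.

Compound list
1 | ethyl 3-oxo-4-phenylbutanoate | CCOC(=O)CC(=O)Cc1ccccc1 | starting material
2 | ethyl 4-formyl-3-oxo-4-phenylbutanoate (enolised, configurationally labile, not isolated) | CCOC(=O)CC(=O)C(C=O)c1ccccc1 | intermediate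
3 | 4-hydroxy-5-phenyl-2H-pyran-2-one | O=c1cc(O)c(-c2ccccc2)co1 | intermediate
4 | O-benzylhydroxylamine | NOCc1ccccc1 | starting material
5 | 1-(benzyloxy)-4-hydroxy-5-phenylpyridin-2(1H)-one | O=c1cc(O)c(-c2ccccc2)cn1OCc1ccccc1 | intermediate
6 | 1,4-bis(benzyloxy)-5-phenylpyridin-2(1H)-one | O=c1cc(OCc2ccccc2)c(-c2ccccc2)cn1OCc1ccccc1 | intermediate
7 | 1,4-bis(benzyloxy)-3-iodo-5-phenylpyridin-2(1H)-one | O=c1c(I)c(OCc2ccccc2)c(-c2ccccc2)cn1OCc1ccccc1 | intermediate
8 | [1,4-bis(benzyloxy)-2-oxo-5-phenyl-1,2-dihydropyridin-3-yl]magnesium chloride (not isolated) | Cl[Mg]c1c(OCc2ccccc2)c(-c2ccccc2)cn(OCc2ccccc2)c1=O | intermediate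
9 | 1,4-bis(benzyloxy)-2-oxo-5-phenyl-1,2-dihydropyridine-3-carbaldehyde | O=Cc1c(OCc2ccccc2)c(-c2ccccc2)cn(OCc2ccccc2)c1=O | intermediate
10 | trans-but-2-ene | C/C=C/C | starting material
11 | (E)-but-2-en-1-ylpotassium (not isolated) | [K+].[CH2-]/C=C/C | intermediate
12 | B-[(E)-but-2-en-1-yl]diisopinocampheylborane, isopinocampheyl groups from (−)-α-pinene (not isolated) | C/C=C/CB([C@H]1C[C@H]2C[C@@H]([C@@H]1C)C2(C)C)[C@H]1C[C@H]2C[C@@H]([C@@H]1C)C2(C)C | intermediate
13 | diisopinocampheylborinate ester of alcohol 14 (not isolated) | C=C[C@@H](C)[C@@H](OB([C@H]1C[C@H]2C[C@@H]([C@@H]1C)C2(C)C)[C@H]1C[C@H]2C[C@@H]([C@@H]1C)C2(C)C)c1c(OCc2ccccc2)c(-c2ccccc2)cn(OCc2ccccc2)c1=O | intermediate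
14 | 1,4-bis(benzyloxy)-3-[(1R,2R)-1-hydroxy-2-methylbut-3-en-1-yl]-5-phenylpyridin-2(1H)-one | C=C[C@@H](C)[C@@H](O)c1c(OCc2ccccc2)c(-c2ccccc2)cn(OCc2ccccc2)c1=O | intermediate
15 | 1,4-bis(benzyloxy)-3-[(1R,2R)-2-methyl-1-(triethylsilyloxy)but-3-en-1-yl]-5-phenylpyridin-2(1H)-one | C=C[C@@H](C)[C@@H](O[Si](CC)(CC)CC)c1c(OCc2ccccc2)c(-c2ccccc2)cn(OCc2ccccc2)c1=O | intermediate
16 | B-alkyl-9-borabicyclo[3.3.1]nonane from 15, boron on the terminal carbon (not isolated) | C1CCC2CCCC1B2CC[C@@H](C)[C@@H](O[Si](CC)(CC)CC)c1c(OCc2ccccc2)c(-c2ccccc2)cn(OCc2ccccc2)c1=O | intermediate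
17 | 1,4-bis(benzyloxy)-3-[(1R,2R)-4-hydroxy-2-methyl-1-(triethylsilyloxy)butyl]-5-phenylpyridin-2(1H)-one | OCC[C@@H](C)[C@@H](O[Si](CC)(CC)CC)c1c(OCc2ccccc2)c(-c2ccccc2)cn(OCc2ccccc2)c1=O | intermediate
18 | (3R,4R)-4-[1,4-bis(benzyloxy)-2-oxo-5-phenyl-1,2-dihydropyridin-3-yl]-3-methyl-4-(triethylsilyloxy)butanoic acid | OC(=O)C[C@@H](C)[C@@H](O[Si](CC)(CC)CC)c1c(OCc2ccccc2)c(-c2ccccc2)cn(OCc2ccccc2)c1=O | intermediate
19 | isobutyl carbonic mixed anhydride of acid 18 (not isolated) | CC(C)COC(=O)OC(=O)C[C@@H](C)[C@@H](O[Si](CC)(CC)CC)c1c(OCc2ccccc2)c(-c2ccccc2)cn(OCc2ccccc2)c1=O | intermediate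
20 | 1,4-bis(benzyloxy)-3-[(1R,2R)-5-diazo-2-methyl-4-oxo-1-(triethylsilyloxy)pentyl]-5-phenylpyridin-2(1H)-one | [N-]=[N+]=CC(=O)C[C@@H](C)[C@@H](O[Si](CC)(CC)CC)c1c(OCc2ccccc2)c(-c2ccccc2)cn(OCc2ccccc2)c1=O | intermediate
21 | 1,4-bis(benzyloxy)-3-[(1R,2R)-5-diazo-1-hydroxy-2-methyl-4-oxopentyl]-5-phenylpyridin-2(1H)-one | [N-]=[N+]=CC(=O)C[C@@H](C)[C@@H](O)c1c(OCc2ccccc2)c(-c2ccccc2)cn(OCc2ccccc2)c1=O | intermediate
22 | 1,4-bis(benzyloxy)-3-[(2R,3R)-3-methyl-5-oxotetrahydro-2H-pyran-2-yl]-5-phenylpyridin-2(1H)-one | O=C1CO[C@@H](c2c(OCc3ccccc3)c(-c3ccccc3)cn(OCc3ccccc3)c2=O)[C@H](C)C1 | intermediate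
23 | 1,4-bis(benzyloxy)-3-[(2R,3R,5Z)-5-(1,3-dioxolan-2-ylmethylidene)-3-methyltetrahydro-2H-pyran-2-yl]-5-phenylpyridin-2(1H)-one (not isolated) | O1CCOC1/C=C1\CO[C@@H](c2c(OCc3ccccc3)c(-c3ccccc3)cn(OCc3ccccc3)c2=O)[C@H](C)C1 | intermediate
24 | 1,4-bis(benzyloxy)-3-[(2R,3R,5Z)-3-methyl-5-(2-oxoethylidene)tetrahydro-2H-pyran-2-yl]-5-phenylpyridin-2(1H)-one | O=C/C=C1\CO[C@@H](c2c(OCc3ccccc3)c(-c3ccccc3)cn(OCc3ccccc3)c2=O)[C@H](C)C1 | intermediate
25 | 1,4-bis(benzyloxy)-3-[(2R,3R,5Z)-5-[(2E)-3-iodoprop-2-en-1-ylidene]-3-methyltetrahydro-2H-pyran-2-yl]-5-phenylpyridin-2(1H)-one | I/C=C/C=C1\CO[C@@H](c2c(OCc3ccccc3)c(-c3ccccc3)cn(OCc3ccccc3)c2=O)[C@H](C)C1 | intermediate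
26 | (R)-2-methylbutanoic acid | CC[C@@H](C)C(O)=O | starting material
27 | (R)-N-methoxy-N,2-dimethylbutanamide | CC[C@@H](C)C(=O)N(C)OC | intermediate
28 | (R)-2-methylbutanal (not isolated) | CC[C@@H](C)C=O | intermediate
29 | 2-[(1E,3R)-3-methylpent-1-en-1-yl]-4,4,5,5-tetramethyl-1,3,2-dioxaborolane | CC[C@@H](C)/C=C/B1OC(C)(C)C(C)(C)O1 | intermediate
30 | 1,4-bis(benzyloxy)-3-[(2R,3R,5Z)-3-methyl-5-[(2E,4E,6R)-6-methylocta-2,4-dien-1-ylidene]tetrahydro-2H-pyran-2-yl]-5-phenylpyridin-2(1H)-one | CC[C@@H](C)/C=C/C=C/C=C1\CO[C@@H](c2c(OCc3ccccc3)c(-c3ccccc3)cn(OCc3ccccc3)c2=O)[C@H](C)C1 | intermediate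
31 | 1,4-dihydroxy-3-[(2R,3R,5Z)-3-methyl-5-[(2E,4E,6R)-6-methylocta-2,4-dien-1-ylidene]tetrahydro-2H-pyran-2-yl]-5-phenylpyridin-2(1H)-one | CC[C@@H](C)/C=C/C=C/C=C1\CO[C@@H](c2c(O)c(-c3ccccc3)cn(O)c2=O)[C@H](C)C1 | target

Total step count: 18. Longest linear sequence: 16 steps (steps 1 to 14, then 17 and 18); steps 15 and 16 make the side-chain boronate.

Steps most likely to fail

Step 13. The acetal-bearing ylide may enolise the ketone instead of adding to it, or it may add with poor geometric control, so that the exocyclic alkene forms as a Z/E mixture; some loss of geometry during acetal hydrolysis is also conceivable. The fallback sets out from ketone 22 and uses a plain alkylidene ylide, reaching the aldehyde oxidation level afterwards. The ylide from [2-(tert-butyldimethylsilyloxy)ethyl]triphenylphosphonium bromide and KN(SiMe3)2 (THF, −78 °C to rt) should give the (Z)-allylic silyl ether F1. Bu4NF in THF should then give the (Z)-allylic alcohol F2, and MnO2 in CH2Cl2 should oxidise it to enal 24, where the route is rejoined.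

Step 18. BCl3 may ionise the ring ether, which is activated on both sides (O1–C6 allylic to the triene, O1–C2 benzylic to the electron-rich pyridone), or cationic species may attack the triene, leading to ring opening, isomerisation or oligomerisation. The fallback sets out from ketone 22, which has no alkene, and moves the debenzylation to that stage. BCl3 and pentamethylbenzene (CH2Cl2, −78 °C) should give the dihydroxypyridone ketone F3, and SEMCl with iPr2NEt the bis(2-trimethylsilylethoxymethyl) ether F4. The olefination of step 13 should then give the dioxolane acetal F5 and, after hydrolysis, the enal F6. The iodo-olefination of step 14 should give the dienyl iodide F7, and coupling with 29 as in step 17 the bis-protected triene F8. Bu4NF in THF would finally release both oxygen functions under non-acidic conditions and return to the route at target 31.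

Step 12. The carbenoid may be diverted into C–H insertion at C2–H (a cyclopentanone), into ylide formation at a benzyl ether or pyridone oxygen, or into intermolecular O–H insertion if addition is too fast. The fallback sets out from hydroxy diazoketone 21 and replaces the carbenoid by a polar ring closure. Aqueous HBr in Et2O at 0 °C should convert the diazoketone into the bromomethyl ketone F9 with loss of nitrogen. Ag2O in CH2Cl2 should then close ring A by intramolecular Williamson etherification (oxygen displacing bromide at C6), returning to the route at ketone 22.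

Further compounds
F1 | step 13 | 1,4-bis(benzyloxy)-3-[(2R,3R,5Z)-5-[2-(tert-butyldimethylsilyloxy)ethylidene]-3-methyltetrahydro-2H-pyran-2-yl]-5-phenylpyridin-2(1H)-one | CC(C)(C)[Si](C)(C)OC/C=C1\CO[C@@H](c2c(OCc3ccccc3)c(-c3ccccc3)cn(OCc3ccccc3)c2=O)[C@H](C)C1
F2 | step 13 | 1,4-bis(benzyloxy)-3-[(2R,3R,5Z)-5-(2-hydroxyethylidene)-3-methyltetrahydro-2H-pyran-2-yl]-5-phenylpyridin-2(1H)-one | OC/C=C1\CO[C@@H](c2c(OCc3ccccc3)c(-c3ccccc3)cn(OCc3ccccc3)c2=O)[C@H](C)C1
F3 | step 18 | 1,4-dihydroxy-3-[(2R,3R)-3-methyl-5-oxotetrahydro-2H-pyran-2-yl]-5-phenylpyridin-2(1H)-one | O=C1CO[C@@H](c2c(O)c(-c3ccccc3)cn(O)c2=O)[C@H](C)C1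
F4 | step 18 | 3-[(2R,3R)-3-methyl-5-oxotetrahydro-2H-pyran-2-yl]-5-phenyl-1,4-bis{[2-(trimethylsilyl)ethoxy]methoxy}pyridin-2(1H)-one | O=C1CO[C@@H](c2c(OCOCC[Si](C)(C)C)c(-c3ccccc3)cn(OCOCC[Si](C)(C)C)c2=O)[C@H](C)C1
F5 | step 18 | 3-[(2R,3R,5Z)-5-(1,3-dioxolan-2-ylmethylidene)-3-methyltetrahydro-2H-pyran-2-yl]-5-phenyl-1,4-bis{[2-(trimethylsilyl)ethoxy]methoxy}pyridin-2(1H)-one | O1CCOC1/C=C1\CO[C@@H](c2c(OCOCC[Si](C)(C)C)c(-c3ccccc3)cn(OCOCC[Si](C)(C)C)c2=O)[C@H](C)C1
F6 | step 18 | 3-[(2R,3R,5Z)-3-methyl-5-(2-oxoethylidene)tetrahydro-2H-pyran-2-yl]-5-phenyl-1,4-bis{[2-(trimethylsilyl)ethoxy]methoxy}pyridin-2(1H)-one | O=C/C=C1\CO[C@@H](c2c(OCOCC[Si](C)(C)C)c(-c3ccccc3)cn(OCOCC[Si](C)(C)C)c2=O)[C@H](C)C1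
F7 | step 18 | 3-[(2R,3R,5Z)-5-[(2E)-3-iodoprop-2-en-1-ylidene]-3-methyltetrahydro-2H-pyran-2-yl]-5-phenyl-1,4-bis{[2-(trimethylsilyl)ethoxy]methoxy}pyridin-2(1H)-one | I/C=C/C=C1\CO[C@@H](c2c(OCOCC[Si](C)(C)C)c(-c3ccccc3)cn(OCOCC[Si](C)(C)C)c2=O)[C@H](C)C1
F8 | step 18 | 3-[(2R,3R,5Z)-3-methyl-5-[(2E,4E,6R)-6-methylocta-2,4-dien-1-ylidene]tetrahydro-2H-pyran-2-yl]-5-phenyl-1,4-bis{[2-(trimethylsilyl)ethoxy]methoxy}pyridin-2(1H)-one | CC[C@@H](C)/C=C/C=C/C=C1\CO[C@@H](c2c(OCOCC[Si](C)(C)C)c(-c3ccccc3)cn(OCOCC[Si](C)(C)C)c2=O)[C@H](C)C1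
F9 | step 12 | 1,4-bis(benzyloxy)-3-[(1R,2R)-5-bromo-1-hydroxy-2-methyl-4-oxopentyl]-5-phenylpyridin-2(1H)-one | BrCC(=O)C[C@@H](C)[C@@H](O)c1c(OCc2ccccc2)c(-c2ccccc2)cn(OCc2ccccc2)c1=O
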